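Lignan numbering is used throughout: ring A is the aromatic ring (C4a, C5–C8, C8a), ring B the saturated ring (C1–C4, C4a, C8a). The four-membered ring is numbered C1' (C=O), C2', C3', C4' (sp3).

## Analysis of the target

Compound 24 is an aryltetralin lignan: a tetralin (rings A and B) with a 4-hydroxy-3-methoxyphenyl ring on C1 and hydroxymethyl groups on C2 and C3. The three stereocentres C1, C2 and C3 are contiguous and 1,2-trans-2,3-trans, with absolute configuration 1R,2S,3S. All three substituents can sit equatorial, so the relative configuration is the thermodynamic one, but the absolute configuration has to be introduced. The sensitive groups are two free phenols on electron-rich rings (easily oxidised), a 1,4-diol and a doubly benzylic C1–H. The hard part is ring A: it is pentasubstituted, with three neighbouring oxygens that are not alike (OMe on C5 and C6, free OH on C7) beside the only aromatic C–H, C8. Such a pattern is awkward to reach by substitution of a benzene and must be combined with enantiocontrol in ring B. The plan rests on the chain C5–C6–C7–C8: four carbons, three oxygenated and one bare, which map onto the four carbons of a reduced squaric ester. Ring A can therefore be grown onto a C8a=C4a double bond of a finished ring B, with C5 arriving as a carbonyl carbon.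

## Retrosynthetic reasoning

**24 back to 21 (protecting groups and one methyl).** The O–benzyl bonds on C7 and on the pendant phenol, the two O–Si bonds and the O–CH3 bond on C5 are cut, leading through 23 and 22 to phenol 21. The ring construction leaves the C5 oxygen as the only free hydroxyl, so methylation there is unambiguous. C7 and the pendant phenol carry the same benzyl group, so a single neutral hydrogenolysis frees both at the very end.

**21 back to 18 (ring A).** The C5–C4a bond is cut and the C5–C8 bond of a four-membered ring is restored, giving cyclobutenone 18. This is the only cut that removes the whole of ring A at once and leaves its oxygen pattern stored in a small ring. Forward, 18 must open to dienylketene 19, close to dienone 20 and aromatise, without touching C1–C3.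

**18 back to 13 and 17 (C8–C8a).** The sp3–sp2 bond between C4' and C8a is cut. C4' of 17 is an allylic, α-keto chloride and so a good electrophile for cross-coupling, and ring B supplies the alkenyl metal as stannane 13. The cut makes the route convergent and turns the bare sp3 carbon of 17 into C8.

**17 back to 14 (four-carbon unit).** The C–Cl bond, the benzyl–oxygen link on C3' and the C4'–H bond are cut, leading through 16 and 15 to dimethyl squarate 14. The order matters. A mixed methyl/benzyl squarate would be reduced at either carbonyl without discrimination, so the symmetric diester 14 is reduced first. In 15 the two methoxy groups are then different: only the one on C3' is part of a vinylogous ester and can be exchanged. That places the removable group on the carbon that becomes C7 and keeps methoxy on the future C6.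

**13 back to 10 (alkenyl metal).** The C8a–Sn bond is cut back to ketone 10 through sulfonylhydrazone 11. The double bond must lie toward C4a and not toward the more acidic benzylic C1. A hydrazone dianion is deprotonated on the side syn to nitrogen, which is the unsubstituted C4a side, so the regiochemistry does not depend on kinetic enolate selectivity.

**10 back to 7 (adjustments on ring B).** Silyl ethers, ketone and alcohols are traced back through 9 and 8 to diester 7. The ketone stage is used to settle C1 by equilibration next to the carbonyl, so the cycloaddition only has to fix C2 and C3.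

**7 back to 5 and 6 (ring B).** The C1–C2 and C3–C4 bonds are cut in a Diels–Alder sense. Diethyl fumarate 6 delivers C2 and C3 with the trans relationship built in. Diene 5 delivers C1 with its aryl group, and the enol ether double bond of the adduct already lies at C8a=C4a. A chiral Lewis acid has to select one face of 6.

**5 back to 1 (diene).** The silyl enol ether and the vinyl ketone are traced back through 4, 3 and 2 to homovanillic acid 1, which contains the pendant ring and C1.

## Alternatives that were turned down

**Alternative 1: oxidative coupling of a cinnamyl cinnamate.** The C2–C3 and C1–C8a bonds are cut, leading to coniferyl 4-hydroxy-2,3-dimethoxycinnamate A1. Forward, a one-electron oxidant (FeCl3 or Ag2O) would turn both phenols into radicals, join the two β-carbons and close the lactone. Ring A would then attack the quinone methide at C1 through C8a to give dihydronaphthalene lactone A2.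
- For it: no protecting groups, two C–C bonds and two rings in one step, and far fewer steps than the chosen route. On step economy it is clearly stronger.
- Against it: phenoxyl radicals also couple through ring carbons and oxygen, and C8a is meta to the ring A phenol, so its nucleophilicity rests on one para methoxy group. Nothing in A1 controls absolute configuration, so A2 would be racemic. The product phenols are more easily oxidised than A1. The C3=C4 double bond of A2 would still have to be reduced with C3 trans to C2.
- Comparison: the chosen route is longer but offers catalyst control of C2/C3, thermodynamic control of C1 and a ring A pattern fixed by constitution.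

**Alternative 2: cationic cyclisation and arylation at C1.** The C1–C8a and C1–aryl bonds are cut, leading to open-chain acetal A3 and guaiacol A4. Forward, acid would ionise the acetal, ring A would close ring B through C8a, and the C1 cation would be captured by A4 para to its hydroxyl to give triacetate A5.
- For it: convergent, the pendant ring is added last, C2 and C3 can come from established asymmetric alkylation chemistry, and attack anti to the C2 substituent should give the 1,2-trans product. In convergence and probably in step count it is at least as good as the chosen route.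
- Against it: two cationic events share one flask. The C1 cation can lose a proton to a C1=C2 alkene, A4 has two activated para positions (para to OH and para to OMe) plus ortho sites, and the acetates are acid-labile. The 4-acetoxy-2,3-dimethoxybenzyl unit of A3 must itself be made with the full oxygen pattern.
- Comparison: the chosen route carries the pendant ring from the first step and never generates a cation at C1.

**Alternative 3: allylsilane closure onto a C4 oxocarbenium ion.** The C3–C4 bond is cut, leading to allylsilane acetal A6. Forward, a Lewis acid (BF3·OEt2 or Me3SiOTf) would ionise the acetal and the γ-carbon of the allylsilane would attack C4 to give vinyl tetralin A7.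
- For it: a dependable six-membered closure through a chair-like transition state, which should place the vinyl group trans to the C2 substituent. No tin and no thermal ketene are needed, so the key step itself is safer than the chosen one.
- Against it: A6 already needs the diarylmethine C1, the C2 stereocentre and a pentasubstituted benzene with an ortho acetal, so the ring A problem is only moved into aromatic substitution chemistry. After closure the C4 methoxy group has to be removed and the vinyl group cut down to CH2OH, which adds steps.
- Comparison: the chosen route builds ring A instead of decorating it and needs no corrective steps after the ring is formed.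

Key step: step 14

Assumption: the sense of induction in step 4 is taken from the usual binding model of the protonated oxazaborolidine (ester carbonyl on boron, α-C–H hydrogen bond to the ring oxygen). It predicts that the catalyst from (S)-diphenylprolinol opens the Si,Si face of 6; if the first adduct shows the opposite sense, the catalyst from (R)-diphenylprolinol is used with no other change.

## Route

Step 1
Reactants: 1 homovanillic acid
Product: 2 benzyl [4-(benzyloxy)-3-methoxyphenyl]acetate
Conditions: BnBr (2.3 equiv), K2CO3, DMF, 60 °C
Reagents that add atoms: benzyl bromide, BrCc1ccccc1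
Why: Williamson O-alkylation of phenoxide and carboxylate in one operation; the ether protects the phenol until the final hydrogenolysis and the ester is the acyl donor for step 2.

Step 2
Reactants: 2 benzyl [4-(benzyloxy)-3-methoxyphenyl]acetate
Product: 4 1-[4-(benzyloxy)-3-methoxyphenyl]but-3-en-2-one, via Weinreb amide 3 (not isolated)
Conditions: MeNH(OMe)·HCl (1.5 equiv), i-PrMgCl (3.0 equiv), THF, −20 °C; then CH2=CHMgBr (2 equiv), −20 → 0 °C; poured into cold 1 M HCl
Reagents that add atoms: vinylmagnesium bromide, C=C[Mg]Br (N,O-dimethylhydroxylamine hydrochloride, CNOC.Cl, enters intermediate 3 only)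
Why: Ester aminolysis by the chloromagnesium amide gives Weinreb amide 3, and the vinyl Grignard reagent adds once because the magnesium chelate holds until the quench (Weinreb ketone synthesis). The acidic quench keeps the freed amine protonated so it cannot add to the enone, which is used at once.

Step 3
Reactants: 4 1-[4-(benzyloxy)-3-methoxyphenyl]but-3-en-2-one
Product: 5 (Z)-1-[4-(benzyloxy)-3-methoxyphenyl]-2-(triisopropylsilyloxy)buta-1,3-diene
Conditions: i-Pr3SiOTf (1.1 equiv), Et3N, CH2Cl2, −78 → 0 °C
Reagents that add atoms: triisopropylsilyl trifluoromethanesulfonate, CC(C)[Si](C(C)C)(C(C)C)OS(=O)(=O)C(F)(F)F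
Why: Soft enolisation; the benzylic CH2 is the only enolisable position, and allylic strain should favour the Z enol ether (aryl cis to oxygen, on the outside of the s-cis diene). Any E isomer cannot reach the s-cis form and stays behind in step 4.

Step 4
Reactants: 5 (Z)-1-[4-(benzyloxy)-3-methoxyphenyl]-2-(triisopropylsilyloxy)buta-1,3-diene; 6 diethyl fumarate
Product: 7 diethyl all-trans-3-[4-(benzyloxy)-3-methoxyphenyl]-4-(triisopropylsilyloxy)cyclohex-4-ene-1,2-dicarboxylate (aryl on lignan C1 trans to the C2 ester; C2 and C3 esters trans; absolute configuration as in the SMILES)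
Conditions: (S)-3,3-diphenyl-1-(2-methylphenyl)tetrahydro-1H,3H-pyrrolo[1,2-c][1,3,2]oxazaborole (20 mol %), HNTf2 (16 mol %), CH2Cl2, −78 → −20 °C
Reagents that add atoms: none
Why: Enantioselective Diels–Alder reaction under chiral cationic oxazaborolidine catalysis: the boron-bound ester of 6 is activated and shielded on one face, the diene adds to the Si,Si face and sets C2 and C3, the E geometry of 6 makes them trans, and the new double bond lies at C8a=C4a as a silyl enol ether. With the enol ether terminus C1 bonding to the β-carbon of the bound ester and that ester endo, the aryl group should come out trans to the C2 ester; any C1 epimer is corrected in step 6.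

Step 5
Reactants: 7 the diester of step 4
Product: 8 [all-trans-3-[4-(benzyloxy)-3-methoxyphenyl]-4-(triisopropylsilyloxy)cyclohex-4-ene-1,2-diyl]dimethanol
Conditions: LiAlH4, THF, 0 °C
Reagents that add atoms: none
Why: Hydride reduction of both esters to primary alcohols; the hindered silyl enol ether and the benzyl ether are inert, and C2 and C3 are not touched.

Step 6
Reactants: 8 the diol of step 5
Product: 9 all-trans-2-[4-(benzyloxy)-3-methoxyphenyl]-3,4-bis(hydroxymethyl)cyclohexan-1-one
Conditions: Bu4NF, THF, 0 °C → rt; then DBU (0.3 equiv), rt
Reagents that add atoms: none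
Why: Fluoride cleaves the enol Si–O bond and protonation gives the ketone; the amidine base then equilibrates the benzylic C1 (α to the ketone) to the isomer with all three substituents equatorial (thermodynamic epimerisation). C2 and C3 carry no acidifying group and keep their configuration.

Step 7
Reactants: 9 the keto diol of step 6
Product: 10 all-trans-2-[4-(benzyloxy)-3-methoxyphenyl]-3,4-bis[(tert-butyldimethylsilyloxy)methyl]cyclohexan-1-one
Conditions: t-BuMe2SiCl, imidazole, DMF, rt
Reagents that add atoms: tert-butyldimethylsilyl chloride, CC(C)(C)[Si](C)(C)Cl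
Why: Silylation of the two primary alcohols; the ketone is not enolised under these conditions, so C1 is unchanged.

Step 8
Reactants: 10 the bis-silyl ketone of step 7
Product: 11 (E)-2,4,6-triisopropylbenzenesulfonylhydrazone of ketone 10
Conditions: 2,4,6-(i-Pr)3C6H2SO2NHNH2, pyridinium p-toluenesulfonate (cat.), THF, rt
Reagents that add atoms: 2,4,6-triisopropylbenzenesulfonyl hydrazide, NNS(=O)(=O)c1c(C(C)C)cc(C(C)C)cc1C(C)C
Why: Hydrazone condensation; the N–N bond should settle anti to the substituted C1 and so syn to the C4a methylene, which fixes the site of deprotonation in step 9.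

Step 9
Reactants: 11 the sulfonylhydrazone of step 8
Product: 13 trimethyl{all-trans-6-[4-(benzyloxy)-3-methoxyphenyl]-4,5-bis[(tert-butyldimethylsilyloxy)methyl]cyclohex-1-en-1-yl}stannane, via vinyllithium 12 (not isolated)
Conditions: n-BuLi (2.2 equiv), THF, −78 → 0 °C; then Me3SnCl, −78 °C → rt
Reagents that add atoms: chlorotrimethylstannane, C[Sn](C)(C)Cl
Why: Shapiro reaction: the second equivalent of base removes a C4a proton syn to the sulfonamide nitrogen, and loss of sulfinate and N2 on warming gives vinyllithium 12 with the double bond only at C8a=C4a; the tin chloride then traps it. C1 is not deprotonated and keeps its configuration.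

Step 10
Reactants: 14 dimethyl squarate
Product: 15 4-hydroxy-2,3-dimethoxycyclobut-2-en-1-one (racemic)
Conditions: LiAlH(Ot-Bu)3, THF, −78 °C
Reagents that add atoms: none
Why: Monoreduction of a squaric diester by 1,2-addition of a hindered hydride to one of two equivalent carbonyls, so no regiochemical question arises; the resulting alkoxide of a vinylogous ester is not reduced further at this temperature.

Step 11
Reactants: 15 4-hydroxy-2,3-dimethoxycyclobut-2-en-1-one
Product: 16 3-(benzyloxy)-4-hydroxy-2-methoxycyclobut-2-en-1-one (racemic)
Conditions: BnOH (3 equiv), NaH (0.1 equiv), THF, 4 Å sieves, 0 °C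
Reagents that add atoms: benzyl alcohol, OCc1ccccc1
Why: Vinylogous transesterification by conjugate addition–elimination: benzyloxide adds to C3', the β-carbon of the enone, and methoxide leaves. The enol ether methoxy group on C2' has no such pathway, so the exchange is regiospecific and puts the removable group on the carbon that becomes C7.

Step 12
Reactants: 16 3-(benzyloxy)-4-hydroxy-2-methoxycyclobut-2-en-1-one
Product: 17 3-(benzyloxy)-4-chloro-2-methoxycyclobut-2-en-1-one (racemic)
Conditions: SOCl2, pyridine, CH2Cl2, −20 → 0 °C
Reagents that add atoms: thionyl chloride, O=S(Cl)Cl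
Why: Chlorodehydroxylation of the secondary, allylic α-keto alcohol through its chlorosulfite; the chloride should rest on C4', where the conjugated vinylogous ester is kept, and pyridine buffers the acid.

Step 13
Reactants: 13 the alkenylstannane of step 9; 17 3-(benzyloxy)-4-chloro-2-methoxycyclobut-2-en-1-one
Product: 18 3-(benzyloxy)-4-{all-trans-6-[4-(benzyloxy)-3-methoxyphenyl]-4,5-bis[(tert-butyldimethylsilyloxy)methyl]cyclohex-1-en-1-yl}-2-methoxycyclobut-2-en-1-one (both C4' epimers)
Conditions: PdCl2(PhCN)2 (5 mol %), P(2-furyl)3 (10 mol %), CuI (10 mol %), dioxane, 40 °C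
Reagents that add atoms: none
Why: Stille coupling: zerovalent palladium formed in the flask inserts into the activated C4'–Cl bond, the alkenyl group is transferred from tin and reductive elimination forms the C8–C8a bond. The mild temperature keeps the product from opening, and both C4' epimers are usable.

Step 14
Reactants: 18 the 4-(cyclohexenyl)cyclobutenone of step 13
Product: 21 7-(benzyloxy)-1-[4-(benzyloxy)-3-methoxyphenyl]-2,3-bis[(tert-butyldimethylsilyloxy)methyl]-6-methoxy-1,2,3,4-tetrahydronaphthalen-5-ol (lignan numbering; 1,2-trans-2,3-trans), via dienylketene 19 (not isolated), via cyclohexadienone 20 (not isolated)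
Conditions: toluene (0.01 M, degassed), 110 °C
Reagents that add atoms: none
Why: Heating opens the cyclobutenone by thermal conrotatory 4π cleavage of the C1'–C4' bond (C5–C8) to a vinylketene; the rotamer with the cyclohexenyl group turned inward is dienylketene 19, whose ketene carbon lies next to C4a. A thermal disrotatory 6π electrocyclisation then joins the ketene carbon (C5) to C4a and closes ring A as cyclohexadienone 20, and enolisation of the C4a hydrogen gives phenol 21. The closest known reaction type is the thermal rearrangement of 4-alkenyl- and 4-arylcyclobut-2-enones, made from 4-chlorocyclobutenones, to phenols. Ring A is closed by a six-membered, all-carbon 6π electrocyclic closure; the only new sp3 centre, C4a in 20, disappears on aromatisation, so no stereocentre is created and C1–C3 lie outside the reacting π system. The selectivity needed is inward rotation of the alkenyl group at C4'; outward rotation gives a ketene that cannot cyclise, but ring opening is reversible at this temperature, so that isomer returns to 18 and the material drains through 19. Regiochemistry is fixed by constitution: C4a is the only alkene terminus within reach, the four-membered ring delivers C5 (OH), C6 (OMe), C7 (OBn) and C8 (H) in that order, and both C4' epimers of 18 give the same product. High dilution and the absence of free hydroxyl groups keep the ketene from dimerising or being trapped.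

Step 15
Reactants: 21 the C5 phenol of step 14
Product: 22 7-(benzyloxy)-1-[4-(benzyloxy)-3-methoxyphenyl]-2,3-bis[(tert-butyldimethylsilyloxy)methyl]-5,6-dimethoxy-1,2,3,4-tetrahydronaphthalene (lignan numbering)
Conditions: MeI, K2CO3, DMF, 40 °C
Reagents that add atoms: iodomethane, CI
Why: Williamson methylation of the only free phenol, on C5.

Step 16
Reactants: 22 the bis-silyl ether of step 15
Product: 23 {7-(benzyloxy)-1-[4-(benzyloxy)-3-methoxyphenyl]-5,6-dimethoxy-1,2,3,4-tetrahydronaphthalene-2,3-diyl}dimethanol (lignan numbering)
Conditions: Bu4NF, THF, rt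
Reagents that add atoms: none
Why: Fluoride desilylation of both primary silyl ethers; benzyl and methyl ethers are inert.

Step 17
Reactants: 23 the dibenzyl ether diol of step 16
Product: 24 (1R,2S,3S)-1-(4-hydroxy-3-methoxyphenyl)-2,3-bis(hydroxymethyl)-5,6-dimethoxy-1,2,3,4-tetrahydronaphthalen-7-ol (lignan numbering; target)
Conditions: H2 (1 atm), Pd/C (10 wt %), EtOAc–MeOH, rt
Reagents that add atoms: none
Why: Hydrogenolysis of both aryl benzyl ethers under neutral conditions; nothing else in the molecule is reducible and the stereocentres are not involved.

## Compound list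

1 | homovanillic acid | COc1cc(CC(=O)O)ccc1O | starting material
2 | benzyl [4-(benzyloxy)-3-methoxyphenyl]acetate | COc1cc(CC(=O)OCc2ccccc2)ccc1OCc1ccccc1 | intermediate
3 | 2-[4-(benzyloxy)-3-methoxyphenyl]-N-methoxy-N-methylacetamide (not isolated) | COc1cc(CC(=O)N(C)OC)ccc1OCc1ccccc1 | intermediate
4 | 1-[4-(benzyloxy)-3-methoxyphenyl]but-3-en-2-one | COc1cc(CC(=O)C=C)ccc1OCc1ccccc1 | intermediate
5 | (Z)-1-[4-(benzyloxy)-3-methoxyphenyl]-2-(triisopropylsilyloxy)buta-1,3-diene | COc1cc(/C=C(\O[Si](C(C)C)(C(C)C)C(C)C)C=C)ccc1OCc1ccccc1 | intermediate
6 | diethyl fumarate | CCOC(=O)/C=C/C(=O)OCC | starting material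
7 | diethyl all-trans-3-[4-(benzyloxy)-3-methoxyphenyl]-4-(triisopropylsilyloxy)cyclohex-4-ene-1,2-dicarboxylate | COc1cc([C@@H]2C(O[Si](C(C)C)(C(C)C)C(C)C)=CC[C@H](C(=O)OCC)[C@H]2C(=O)OCC)ccc1OCc1ccccc1 | intermediate
8 | [all-trans-3-[4-(benzyloxy)-3-methoxyphenyl]-4-(triisopropylsilyloxy)cyclohex-4-ene-1,2-diyl]dimethanol | COc1cc([C@@H]2C(O[Si](C(C)C)(C(C)C)C(C)C)=CC[C@H](CO)[C@H]2CO)ccc1OCc1ccccc1 | intermediate
9 | all-trans-2-[4-(benzyloxy)-3-methoxyphenyl]-3,4-bis(hydroxymethyl)cyclohexan-1-one | COc1cc([C@@H]2C(=O)CC[C@H](CO)[C@H]2CO)ccc1OCc1ccccc1 | intermediate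
10 | all-trans-2-[4-(benzyloxy)-3-methoxyphenyl]-3,4-bis[(tert-butyldimethylsilyloxy)methyl]cyclohexan-1-one | COc1cc([C@@H]2C(=O)CC[C@H](CO[Si](C)(C)C(C)(C)C)[C@H]2CO[Si](C)(C)C(C)(C)C)ccc1OCc1ccccc1 | intermediate
11 | (E)-2,4,6-triisopropylbenzenesulfonylhydrazone of 10 | COc1cc([C@@H]2/C(=N/NS(=O)(=O)c3c(C(C)C)cc(C(C)C)cc3C(C)C)CC[C@H](CO[Si](C)(C)C(C)(C)C)[C@H]2CO[Si](C)(C)C(C)(C)C)ccc1OCc1ccccc1 | intermediate
12 | cyclohexenyllithium from 11, lithium on C8a (not isolated) | COc1cc([C@@H]2C([Li])=CC[C@H](CO[Si](C)(C)C(C)(C)C)[C@H]2CO[Si](C)(C)C(C)(C)C)ccc1OCc1ccccc1 | intermediate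
13 | trimethyl{all-trans-6-[4-(benzyloxy)-3-methoxyphenyl]-4,5-bis[(tert-butyldimethylsilyloxy)methyl]cyclohex-1-en-1-yl}stannane | COc1cc([C@@H]2C([Sn](C)(C)C)=CC[C@H](CO[Si](C)(C)C(C)(C)C)[C@H]2CO[Si](C)(C)C(C)(C)C)ccc1OCc1ccccc1 | intermediate
14 | dimethyl squarate | COC1=C(OC)C(=O)C1=O | starting material
15 | 4-hydroxy-2,3-dimethoxycyclobut-2-en-1-one | COC1=C(OC)C(O)C1=O | intermediate
16 | 3-(benzyloxy)-4-hydroxy-2-methoxycyclobut-2-en-1-one | COC1=C(OCc2ccccc2)C(O)C1=O | intermediate
17 | 3-(benzyloxy)-4-chloro-2-methoxycyclobut-2-en-1-one | COC1=C(OCc2ccccc2)C(Cl)C1=O | intermediate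
18 | 3-(benzyloxy)-4-(ring B cyclohexenyl)-2-methoxycyclobut-2-en-1-one, C4' unspecified | COc1cc([C@@H]2C(C3C(=O)C(OC)=C3OCc3ccccc3)=CC[C@H](CO[Si](C)(C)C(C)(C)C)[C@H]2CO[Si](C)(C)C(C)(C)C)ccc1OCc1ccccc1 | intermediate
19 | dienylketene, cyclohexenyl and ketenyl groups cis on the central double bond (not isolated) | COc1cc([C@@H]2C(/C=C(OCc3ccccc3)\C(OC)=C=O)=CC[C@H](CO[Si](C)(C)C(C)(C)C)[C@H]2CO[Si](C)(C)C(C)(C)C)ccc1OCc1ccccc1 | intermediate
20 | 4a-H cyclohexa-2,4-dienone, C5 carbonyl (not isolated) | COc1cc([C@@H]2C3=CC(OCc4ccccc4)=C(OC)C(=O)C3C[C@H](CO[Si](C)(C)C(C)(C)C)[C@H]2CO[Si](C)(C)C(C)(C)C)ccc1OCc1ccccc1 | intermediate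
21 | tetralin with C5 phenol, C6 OMe, C7 benzyl ether, bis-silyl ether | COc1cc([C@@H]2c3cc(OCc4ccccc4)c(OC)c(O)c3C[C@H](CO[Si](C)(C)C(C)(C)C)[C@H]2CO[Si](C)(C)C(C)(C)C)ccc1OCc1ccccc1 | intermediate
22 | tetralin with C5 and C6 OMe, C7 benzyl ether, bis-silyl ether | COc1cc([C@@H]2c3cc(OCc4ccccc4)c(OC)c(OC)c3C[C@H](CO[Si](C)(C)C(C)(C)C)[C@H]2CO[Si](C)(C)C(C)(C)C)ccc1OCc1ccccc1 | intermediate
23 | dibenzyl ether diol | COc1cc([C@@H]2c3cc(OCc4ccccc4)c(OC)c(OC)c3C[C@H](CO)[C@H]2CO)ccc1OCc1ccccc1 | intermediate
24 | (1R,2S,3S)-1-(4-hydroxy-3-methoxyphenyl)-2,3-bis(hydroxymethyl)-5,6-dimethoxy-1,2,3,4-tetrahydronaphthalen-7-ol (lignan numbering) | COc1cc([C@@H]2c3cc(O)c(OC)c(OC)c3C[C@H](CO)[C@H]2CO)ccc1O | target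

## Step count and least certain steps

Total step count: 17. Longest linear sequence: 14 (steps 1–9 and 13–17); steps 10–12 build the four-carbon fragment separately.

**Step 14 (key step).** The alkenyl group may rotate outward in most ring-opening events, and the non-cyclising ketene may then be lost by dimerisation or capture by traces of water before it can return to 18. The aryl group on C1 also crowds the C8a terminus and may slow the closure. Fallback: from 18, irradiation (350 nm, benzene, 20 °C) opens the ring photochemically, a mode known to favour inward rotation where heat favours outward, and the inward ketene closes at ambient temperature to 21. No new compound is formed (entry F0).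

**Step 4.** Facial selectivity may be poor with this 1-aryl diene, or the acidic catalyst may desilylate or oligomerise the diene before cycloaddition; the endo/exo ratio does not matter because C1 is reset in step 6. Fallback: from 5, an auxiliary-controlled cycloaddition. (S)-4-Benzyloxazolidin-2-one is acylated with ethyl fumaroyl chloride (n-BuLi, THF) to (S)-4-benzyl-3-[(E)-3-(ethoxycarbonyl)acryloyl]oxazolidin-2-one F1. Its Me2AlCl chelate should expose the same Si,Si face to 5 at −78 °C and give the imide ester cycloadduct F2. LiBH4 in THF–MeOH would reduce imide and ester together and return the route at diol 8.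

**Step 9.** The vinyllithium may be protonated by solvent or may metalate the benzyl ether before it is trapped, and a minor Z hydrazone would deprotonate at C1. Fallback: from ketone 10, kinetic deprotonation with KN(SiMe3)2 at −78 °C and trapping with PhNTf2 gives the cyclohexenyl triflate F3. Pd(PPh3)4-catalysed stannylation with Me3SnSnMe3 and LiCl returns the route at 13.

**Step 11.** The alkoxide of 15 may open the four-membered ring faster than benzyloxide exchanges at C3', or the exchange may stop short of completion. Fallback: from 15, silylation (t-BuMe2SiCl, imidazole) gives 4-(tert-butyldimethylsilyloxy)-2,3-dimethoxycyclobut-2-en-1-one F4, in which no alkoxide can form. The same exchange gives 3-(benzyloxy)-4-(tert-butyldimethylsilyloxy)-2-methoxycyclobut-2-en-1-one F5, and buffered fluoride (Bu4NF, AcOH) returns the route at 16.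

**Step 13.** Transmetalation from the hindered stannane may be slow, so that homocoupling or premature ring opening of the product takes over. Fallback: from 11, vinyllithium 12 is made as in step 9 and transmetalated with ZnCl2 to the alkenylzinc chloride F6. Negishi coupling with 17 (Pd(PPh3)4, THF, rt) returns the route at 18.

## Further compounds

F0 | step 14 | none | none
F1 | step 4 | (S)-4-benzyl-3-[(E)-3-(ethoxycarbonyl)acryloyl]oxazolidin-2-one | CCOC(=O)/C=C/C(=O)N1[C@@H](Cc2ccccc2)COC1=O
F2 | step 4 | imide ester cycloadduct, imide on lignan C3, ethyl ester on C2, silyl enol ether at C8a | COc1cc([C@@H]2C(O[Si](C(C)C)(C(C)C)C(C)C)=CC[C@H](C(=O)N3[C@@H](Cc4ccccc4)COC3=O)[C@H]2C(=O)OCC)ccc1OCc1ccccc1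
F3 | step 9 | all-trans-6-[4-(benzyloxy)-3-methoxyphenyl]-4,5-bis[(tert-butyldimethylsilyloxy)methyl]cyclohex-1-en-1-yl trifluoromethanesulfonate | COc1cc([C@@H]2C(OS(=O)(=O)C(F)(F)F)=CC[C@H](CO[Si](C)(C)C(C)(C)C)[C@H]2CO[Si](C)(C)C(C)(C)C)ccc1OCc1ccccc1
F4 | step 11 | 4-(tert-butyldimethylsilyloxy)-2,3-dimethoxycyclobut-2-en-1-one | COC1=C(OC)C(O[Si](C)(C)C(C)(C)C)C1=O
F5 | step 11 | 3-(benzyloxy)-4-(tert-butyldimethylsilyloxy)-2-methoxycyclobut-2-en-1-one | COC1=C(OCc2ccccc2)C(O[Si](C)(C)C(C)(C)C)C1=O
F6 | step 13 | alkenylzinc chloride, zinc on C8a | COc1cc([C@@H]2C([Zn]Cl)=CC[C@H](CO[Si](C)(C)C(C)(C)C)[C@H]2CO[Si](C)(C)C(C)(C)C)ccc1OCc1ccccc1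
A1 | alternative 1 | coniferyl 4-hydroxy-2,3-dimethoxycinnamate | COc1cc(/C=C/COC(=O)/C=C/c2ccc(O)c(OC)c2OC)ccc1O
A2 | alternative 1 | 1-aryl-1,2-dihydronaphthalene fused to a butenolide, both phenols free | COc1cc([C@@H]2c3cc(O)c(OC)c(OC)c3C=C3C(=O)OC[C@@H]23)ccc1O
A3 | alternative 2 | open-chain C1 dimethyl acetal with 4-acetoxy-2,3-dimethoxybenzyl group and two acetoxymethyl groups | COc1c(C[C@H](COC(C)=O)[C@H](C(OC)OC)COC(C)=O)ccc(OC(C)=O)c1OC
A4 | alternative 2 | guaiacol | COc1ccccc1O
A5 | alternative 2 | target as its triacetate, guaiacyl phenol free | COc1cc([C@@H]2c3cc(OC(C)=O)c(OC)c(OC)c3C[C@H](COC(C)=O)[C@H]2COC(C)=O)ccc1O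
A6 | alternative 3 | allylsilane with C4 dimethyl acetal on ring A | COc1cc([C@H](c2cc(OCc3ccccc3)c(OC)c(OC)c2C(OC)OC)[C@H](COCc2ccccc2)/C=C/C[Si](C)(C)C)ccc1OCc1ccccc1
A7 | alternative 3 | 1-aryl-4-methoxy-3-vinyltetralin, C4 epimers | COc1cc([C@@H]2c3cc(OCc4ccccc4)c(OC)c(OC)c3C(OC)[C@H](C=C)[C@H]2COCc2ccccc2)ccc1OCc1ccccc1
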